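- Compare the two charges first: in alder and cedar the nucleophile, at 0.400 M, stands below the electrophile, at 0.50 M. Each target takes one of each, so the nucleophile is the limiting reagent, and the reacted part of the electrophile stops at 80.0 %, the ceiling, which is nucleophile charged divided by electrophile charged.

| setting | Friday's | Monday's | alder | cedar |
|---|---|---|---|---|
| electrophile | 0.50 M | 0.50 M | 0.50 M | 0.50 M |
| nucleophile | 0.40 M | 0.40 M | 0.400 M | 0.400 M |
| free base | 0.15 M | 0.41 M | 0.250 M | 0.500 M |
| remark | run made earlier | run made earlier |  |  |
| time |  |  | 15 min | 15 min |

| run | time / min | electrophile / % | target / % |
|---|---|---|---|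
| Friday's | 0.667 | 69.3 | 30.3 |
| Friday's | 2.00 | 55.9 | 44.0 |
| Friday's | 4.00 | 45.1 | 54.5 |
| Friday's | 5.00 | 41.0 | 58.5 |
| Friday's | 8.00 | 32.6 | 67.8 |
| Monday's | 0.667 | 68.9 | 30.7 |
| Monday's | 1.00 | 63.6 | 36.3 |
| Monday's | 2.00 | 54.6 | 45.6 |
| Monday's | 4.00 | 43.0 | 56.4 |
| Monday's | 8.00 | 30.0 | 70.7 |

(readings scatter by 0.3 percentage points)

- part of the electrophile that has reacted at the end, alder
- part of the electrophile that has reacted at the end, cedar
- what raising the concentration of free base from its lowest to its highest value here does to the part of the electrophile that has reacted (changes below 5 percentage points count as none) (it rises / no change / it falls)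

- the numbers in the tables scatter by 0.3 percentage points (one standard deviation)
- on the list of suspects stand: electrophile + nucleophile -> acid set free + target; nucleophile + acid set free <-> protonated nucleophile; acid set free + free base <-> salt of the base; acid set free -> by-product carried off

- That ceiling is your bound from above. For a bound from below, take the earlier runs: the reacted part grows through both, and Monday's run, with more free base, stood ahead of Friday's at 8.00 min.
- Friday's run had less free base than alder, and it had reacted 67.4 % at that time. Monday's had less than cedar, and it had reacted 70.0 %.
- Now tighten by watching the gap to the ceiling. In Friday's run it went from 25 percentage points at 4.00 min to 13 points at 8.00 min, which is half.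
- My own reckoning carries that pace on to 15 min, an assumption rather than a proof. This puts the lower edge for alder at 76.2 %. Monday's gaps, treated the same way, put it for cedar at 77.7 %.
- Both flasks then lie within 3.8 points of the ceiling, less than 5 points, so I expect no change between them.
- The forecast gives 76 % for alder, 77 % for cedar and no change, holding that “The base therefore seems weak”; each of its two numbers stands above the reading of the matching earlier run at 8.00 min and below the ceiling.
- The flask gives 77.5 % for alder and 78.3 % for cedar, a difference of 0.8 points: no change.

    electrophile + nucleophile → acid set free + target (k = 0.0450 /M/s)
    nucleophile + acid set free ⇌ protonated nucleophile, settled at all times (K = 360 /M)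
    acid set free + free base ⇌ salt of the base (K = 7100 /M, k = 0.230 /M/s)
    acid set free → by-product carried off (k = 0.0770 /s)

- At 15 min alder stands 2.5 points under its ceiling, with 2.44 % of its own nucleophile charge still free, and left for 150 min it gives 80.0 %. The answer for alder has moved by 5 points once the electrophile reaches 0.543 M. A further flask like alder, with 0.85 M of electrophile, has its ceiling at 47.1 %, and at 15 min it gives 47.1 %.

The numbers in the tables are simulated for an exercise; scatter was added.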